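**Retrosynthetic overview**
- The side-chain ketone comes from a late alcohol oxidation; the ring–alkenyl bond is cut by Stille coupling into a dienone triflate and an (E)-alkenylstannane.
- The carbocycle is opened by an intramolecular aldol addition (ethyl ketone enolate onto a cis-held enal); silylation, enol triflation, desilylation and oxidation turn the ketol into the regiodefined triflate.
- The quaternary stereocentre is cut by an asymmetric vinylic substitution of a pyranonyl ketone on (Z)-3-iodo-2-methylacrolein.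
- The pyranonyl ketone comes from a β-keto ester dianion (acylation, lactonisation, O-methylation, acylation); the stannane comes from a Marshall propargylation.
- Ring order: pyranone first (step 2), carbocycle second (step 8).

Assumption: the facial sense of the phase-transfer catalyst in step 7 is taken by analogy; if the cinchonidinium salt gives ent-13, its cinchoninium pseudoenantiomer is used.

**Route**

Step 1
Reactants: 1 methyl 2-methyl-3-oxopentanoate; 2 N-methoxy-N-methylpropanamide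
Product: 4 methyl 2,4-dimethyl-3,5-dioxoheptanoate, via sodium lithium dianion 3 (not isolated)
Conditions: NaH, THF, 0 °C; n-BuLi, 0 °C; 2, −78 → 0 °C; then 1 M HCl
Reagents that add atoms: none
Why: The β-keto ester dianion reacts at its γ-carbon in a Claisen-type dianion acylation, and the chelated Weinreb adduct survives until the quench so the acidic product never meets base.

Step 2
Reactants: 4 methyl 2,4-dimethyl-3,5-dioxoheptanoate
Product: 5 6-ethyl-4-hydroxy-3,5-dimethyl-2H-pyran-2-one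
Conditions: DBU, toluene, 80 °C; then 1 M HCl
Reagents that add atoms: none
Why: DBU enolises the 3,5-diketo ester and the C5 enol oxygen closes onto the ester with loss of methanol (lactonisation) to give the 4-hydroxy-2-pyranone.

Step 3
Reactants: 5 6-ethyl-4-hydroxy-3,5-dimethyl-2H-pyran-2-one
Product: 6 2-ethyl-6-methoxy-3,5-dimethyl-4H-pyran-4-one
Conditions: MeOTf, CH2Cl2, 23 °C; aq. NaHCO3
Reagents that add atoms: methyl trifluoromethanesulfonate, COS(=O)(=O)C(F)(F)F
Why: Under neutral conditions the hard methylating agent alkylates the lactone carbonyl oxygen, which after proton loss gives the 2-methoxy-4-pyranone regioisomer (regioselective O-methylation).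

Step 4
Reactants: 6 2-ethyl-6-methoxy-3,5-dimethyl-4H-pyran-4-one; 2 N-methoxy-N-methylpropanamide
Product: 8 rac-2-methoxy-3,5-dimethyl-6-(3-oxopentan-2-yl)-4H-pyran-4-one, via lithium dienolate 7 (not isolated)
Conditions: LiN(SiMe3)2, THF, −78 °C; 2, −78 → 0 °C; then AcOH
Reagents that add atoms: none
Why: The only acidic C–H of the fully substituted pyranone is the vinylogous CH2 of the ethyl group, so its lithium dienolate is C-acylated by the Weinreb amide (vinylogous enolate acylation) to the doubly activated methine ketone.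

Step 5
Reactants: 9 prop-2-yn-1-ol
Product: 11 (Z)-3-iodo-2-methylprop-2-en-1-ol, via magnesium chelate 10 (not isolated)
Conditions: MeMgBr, CuI (10 mol%), THF, −10 → 23 °C; I2, −10 °C; then 1 M HCl
Reagents that add atoms: methylmagnesium bromide, C[Mg]Br; iodine, II
Why: Copper-catalysed carbomagnesiation of the magnesium propargyl alkoxide is anti because the alkoxide holds magnesium in a five-membered chelate, so iodinolysis with retention puts iodine cis to CH2OH.

Step 6
Reactants: 11 (Z)-3-iodo-2-methylprop-2-en-1-ol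
Product: 12 (Z)-3-iodo-2-methylprop-2-enal
Conditions: DMP, CH2Cl2, 0 °C, dark; used at once
Reagents that add atoms: none
Why: Dess–Martin oxidation of the primary allylic alcohol is fast and neutral, so the Z geometry of the non-enolisable β-iodo enal is kept.

Step 7
Reactants: 8 rac-2-methoxy-3,5-dimethyl-6-(3-oxopentan-2-yl)-4H-pyran-4-one; 12 (Z)-3-iodo-2-methylprop-2-enal
Product: 13 (2Z,4R)-4-(6-methoxy-3,5-dimethyl-4-oxo-4H-pyran-2-yl)-2,4-dimethyl-5-oxohept-2-enal
Conditions: N-(9-anthracenylmethyl)-O-allylcinchonidinium bromide (10 mol%), Cs2CO3, toluene/CHCl3 7:1, −30 °C, dark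
Reagents that add atoms: none
Why: In this asymmetric nucleophilic vinylic substitution (conjugate addition–elimination under chiral phase-transfer catalysis) the enolate of 8 is paired with the cinchona ammonium cation, which shields one face and so sets the quaternary centre, while fast loss of iodide from the adduct keeps the Z geometry.

Step 8
Reactants: 13 (2Z,4R)-4-(6-methoxy-3,5-dimethyl-4-oxo-4H-pyran-2-yl)-2,4-dimethyl-5-oxohept-2-enal
Product: 16 (2R)-2-(6-methoxy-3,5-dimethyl-4-oxo-4H-pyran-2-yl)-2,4,6-trimethyl-5-[(triethylsilyl)oxy]cyclohex-3-en-1-one (C5/C6 epimers), via lithium enolate 14 (not isolated), via lithium aldolate 15 (not isolated)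
Conditions: LiN(SiMe3)2, THF, −78 °C; TESOTf, −78 → −40 °C; aq. NaHCO3
Reagents that add atoms: triethylsilyl trifluoromethanesulfonate, CC[Si](CC)(CC)OS(=O)(=O)C(F)(F)F
Why: The ketone can enolise only at the ethyl CH2 and the non-enolisable aldehyde is held cis, so the enolate closes the six-membered ring by intramolecular aldol addition (6-enolendo-exo-trig) and the aldolate is silylated before retro-aldol or dehydration, the two new centres forming as a mixture that steps 9 and 11 erase.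

Step 9
Reactants: 16 (2R)-2-(6-methoxy-3,5-dimethyl-4-oxo-4H-pyran-2-yl)-2,4,6-trimethyl-5-[(triethylsilyl)oxy]cyclohex-3-en-1-one
Product: 18 (6R)-6-(6-methoxy-3,5-dimethyl-4-oxo-4H-pyran-2-yl)-2,4,6-trimethyl-3-[(triethylsilyl)oxy]cyclohexa-1,4-dien-1-yl trifluoromethanesulfonate (C3 epimers), via potassium enolate 17 (not isolated)
Conditions: KN(SiMe3)2, THF, −78 °C; Comins' reagent, −78 °C; aq. NH4Cl
Reagents that add atoms: N-(5-chloropyridin-2-yl)-1,1,1-trifluoro-N-(trifluoromethylsulfonyl)methanesulfonamide, Clc1ccc(nc1)N(S(=O)(=O)C(F)(F)F)S(=O)(=O)C(F)(F)F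
Why: The ketone has a single α-hydrogen because its other α-carbon is quaternary, so kinetic enolate triflation with the reactive pyridyl triflimide at −78 °C gives one enol triflate regioisomer before β-elimination of silyloxide can compete.

Step 10
Reactants: 18 (6R)-6-(6-methoxy-3,5-dimethyl-4-oxo-4H-pyran-2-yl)-2,4,6-trimethyl-3-[(triethylsilyl)oxy]cyclohexa-1,4-dien-1-yl trifluoromethanesulfonate
Product: 19 (6R)-3-hydroxy-6-(6-methoxy-3,5-dimethyl-4-oxo-4H-pyran-2-yl)-2,4,6-trimethylcyclohexa-1,4-dien-1-yl trifluoromethanesulfonate (C3 epimers)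
Conditions: HF·pyridine, pyridine, THF, 0 °C
Reagents that add atoms: none
Why: Buffered fluoride cleaves the secondary triethylsilyl ether (desilylation) while the vinyl triflate is untouched and no free acid is present to ionise the bis-allylic alcohol.

Step 11
Reactants: 19 (6R)-3-hydroxy-6-(6-methoxy-3,5-dimethyl-4-oxo-4H-pyran-2-yl)-2,4,6-trimethylcyclohexa-1,4-dien-1-yl trifluoromethanesulfonate
Product: 20 (6R)-6-(6-methoxy-3,5-dimethyl-4-oxo-4H-pyran-2-yl)-2,4,6-trimethyl-3-oxocyclohexa-1,4-dien-1-yl trifluoromethanesulfonate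
Conditions: DMP, pyridine, CH2Cl2, 0 → 23 °C
Reagents that add atoms: none
Why: Dess–Martin oxidation of the bis-allylic alcohol gives the cross-conjugated dienone and turns the triflate into a vinylogous acyl triflate that is activated for oxidative addition.

Step 12
Reactants: 21 (R)-but-3-yn-2-ol
Product: 22 (R)-but-3-yn-2-yl methanesulfonate
Conditions: MsCl, Et3N, CH2Cl2, −78 → 0 °C
Reagents that add atoms: methanesulfonyl chloride, CS(=O)(=O)Cl
Why: Mesylation takes place at oxygen and does not touch the stereocentre.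

Step 13
Reactants: 22 (R)-but-3-yn-2-yl methanesulfonate; 23 propanal
Product: 25 (3R,4S)-4-methylhex-5-yn-3-ol, via allenylzinc 24 (not isolated)
Conditions: Pd(OAc)2 (5 mol%), PPh3 (5 mol%), Et2Zn, THF, −78 → −20 °C; then 1 M HCl
Reagents that add atoms: none
Why: In this Marshall propargylation zerovalent palladium displaces the mesylate anti (SN2') and the derived allenylzinc adds to propanal through a cyclic SE2' transition state, so the methyl-bearing carbon forms with net inversion (4S) and the carbinol anti to it (3R, major; this centre is oxidised in step 17).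

Step 14
Reactants: 25 (3R,4S)-4-methylhex-5-yn-3-ol
Product: 27 (3R,4S)-4-methylhept-5-yn-3-ol, via dilithio alkoxide acetylide 26 (not isolated)
Conditions: n-BuLi (2.05 equiv), THF, −78 → −20 °C; MeI (1.05 equiv), −20 → 23 °C; then 1 M HCl
Reagents that add atoms: iodomethane, CI
Why: In the alkoxide–acetylide dianion the acetylide carbon is the faster nucleophile towards one equivalent of iodomethane (acetylide alkylation), and neither stereocentre is touched.

Step 15
Reactants: 27 (3R,4S)-4-methylhept-5-yn-3-ol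
Product: 28 (3R,4S,5E)-4-methyl-6-(tributylstannyl)hept-5-en-3-ol
Conditions: Bu3SnH, Pd(PPh3)2Cl2 (3 mol%), THF, 0 → 23 °C
Reagents that add atoms: tributyltin hydride, CCCC[SnH](CCCC)CCCC
Why: Palladium-catalysed hydrostannation is a syn addition that puts tin on the less hindered, methyl-bearing alkyne carbon, which gives the E alkenylstannane.

Step 16
Reactants: 20 (6R)-6-(6-methoxy-3,5-dimethyl-4-oxo-4H-pyran-2-yl)-2,4,6-trimethyl-3-oxocyclohexa-1,4-dien-1-yl trifluoromethanesulfonate; 28 (3R,4S,5E)-4-methyl-6-(tributylstannyl)hept-5-en-3-ol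
Product: 29 (4S)-3-[(2E,4S,5R)-5-hydroxy-4-methylhept-2-en-2-yl]-4-(6-methoxy-3,5-dimethyl-4-oxo-4H-pyran-2-yl)-2,4,6-trimethylcyclohexa-2,5-dien-1-one
Conditions: Pd(PPh3)4 (10 mol%), CuCl, LiCl, DMSO, 60 °C, degassed
Reagents that add atoms: none
Why: Stille coupling of the vinylogous acyl triflate with the alkenylstannane, helped by CuCl/LiCl for the hindered sp2–sp2 bond, proceeds with retention of alkene geometry and touches no stereocentre.

Step 17
Reactants: 29 (4S)-3-[(2E,4S,5R)-5-hydroxy-4-methylhept-2-en-2-yl]-4-(6-methoxy-3,5-dimethyl-4-oxo-4H-pyran-2-yl)-2,4,6-trimethylcyclohexa-2,5-dien-1-one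
Product: 30 (4S)-4-(6-methoxy-3,5-dimethyl-4-oxo-4H-pyran-2-yl)-2,4,6-trimethyl-3-[(2E,4S)-4-methyl-5-oxohept-2-en-2-yl]cyclohexa-2,5-dien-1-one
Conditions: DMP, pyridine, CH2Cl2, 0 °C; neutral work-up
Reagents that add atoms: none
Why: Buffered Dess–Martin oxidation turns the secondary alcohol into the ethyl ketone under non-acidic, non-epimerising conditions, so the α-methyl centre of the β,γ-unsaturated ketone stays S.

**Compound list**

1 | methyl 2-methyl-3-oxopentanoate | CCC(=O)C(C)C(=O)OC | starting material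
2 | N-methoxy-N-methylpropanamide | CCC(=O)N(C)OC | starting material
3 | sodium lithium dianion of 1 (not isolated) | [Na+].[Li+].C[CH-]C(=O)[C-](C)C(=O)OC | intermediate
4 | methyl 2,4-dimethyl-3,5-dioxoheptanoate (tautomer/diastereomer mixture) | CCC(=O)C(C)C(=O)C(C)C(=O)OC | intermediate
5 | 6-ethyl-4-hydroxy-3,5-dimethyl-2H-pyran-2-one | CCc1oc(=O)c(C)c(O)c1C | intermediate
6 | 2-ethyl-6-methoxy-3,5-dimethyl-4H-pyran-4-one | CCc1oc(OC)c(C)c(=O)c1C | intermediate
7 | lithium dienolate of 6 (not isolated) | CC=C1OC(OC)=C(C)C(O[Li])=C1C | intermediate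
8 | rac-2-methoxy-3,5-dimethyl-6-(3-oxopentan-2-yl)-4H-pyran-4-one | CCC(=O)C(C)c1oc(OC)c(C)c(=O)c1C | intermediate
9 | prop-2-yn-1-ol | C#CCO | starting material
10 | cyclic (Z)-alkenylmagnesium alkoxide chelate (not isolated) | CC1=C[Mg]OC1 | intermediate
11 | (Z)-3-iodo-2-methylprop-2-en-1-ol | OC/C(C)=C\I | intermediate
12 | (Z)-3-iodo-2-methylprop-2-enal | O=C/C(C)=C\I | intermediate
13 | (2Z,4R)-4-(6-methoxy-3,5-dimethyl-4-oxo-4H-pyran-2-yl)-2,4-dimethyl-5-oxohept-2-enal | CCC(=O)[C@](C)(/C=C(/C)C=O)c1oc(OC)c(C)c(=O)c1C | intermediate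
14 | lithium enolate of 13 at the ethyl ketone (not isolated) | CC=C(O[Li])[C@](C)(/C=C(/C)C=O)c1oc(OC)c(C)c(=O)c1C | intermediate
15 | lithium aldolate, (2R)-ring ketone with C5–OLi, C5/C6 epimers (not isolated) | O=C1C(C)C(O[Li])C(C)=C[C@]1(C)c1oc(OC)c(C)c(=O)c1C | intermediate
16 | (2R)-2-(6-methoxy-3,5-dimethyl-4-oxo-4H-pyran-2-yl)-2,4,6-trimethyl-5-[(triethylsilyl)oxy]cyclohex-3-en-1-one (C5/C6 epimers) | O=C1C(C)C(O[Si](CC)(CC)CC)C(C)=C[C@]1(C)c1oc(OC)c(C)c(=O)c1C | intermediate
17 | potassium enolate of 16 (not isolated) | [K]OC1=C(C)C(O[Si](CC)(CC)CC)C(C)=C[C@]1(C)c1oc(OC)c(C)c(=O)c1C | intermediate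
18 | (6R)-6-(6-methoxy-3,5-dimethyl-4-oxo-4H-pyran-2-yl)-2,4,6-trimethyl-3-[(triethylsilyl)oxy]cyclohexa-1,4-dien-1-yl trifluoromethanesulfonate (C3 epimers) | FC(F)(F)S(=O)(=O)OC1=C(C)C(O[Si](CC)(CC)CC)C(C)=C[C@]1(C)c1oc(OC)c(C)c(=O)c1C | intermediate
19 | (6R)-3-hydroxy-6-(6-methoxy-3,5-dimethyl-4-oxo-4H-pyran-2-yl)-2,4,6-trimethylcyclohexa-1,4-dien-1-yl trifluoromethanesulfonate (C3 epimers) | FC(F)(F)S(=O)(=O)OC1=C(C)C(O)C(C)=C[C@]1(C)c1oc(OC)c(C)c(=O)c1C | intermediate
20 | (6R)-6-(6-methoxy-3,5-dimethyl-4-oxo-4H-pyran-2-yl)-2,4,6-trimethyl-3-oxocyclohexa-1,4-dien-1-yl trifluoromethanesulfonate | FC(F)(F)S(=O)(=O)OC1=C(C)C(=O)C(C)=C[C@]1(C)c1oc(OC)c(C)c(=O)c1C | intermediate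
21 | (R)-but-3-yn-2-ol | C#C[C@@H](C)O | starting material
22 | (R)-but-3-yn-2-yl methanesulfonate | C#C[C@@H](C)OS(C)(=O)=O | intermediate
23 | propanal | CCC=O | starting material
24 | (P)-buta-1,2-dien-1-yl(ethyl)zinc (not isolated; axial chirality not encoded in the SMILES) | CC=C=C[Zn]CC | intermediate
25 | (3R,4S)-4-methylhex-5-yn-3-ol | CC[C@@H](O)[C@@H](C)C#C | intermediate
26 | dilithio alkoxide acetylide of 25 (not isolated) | CC[C@@H](O[Li])[C@@H](C)C#C[Li] | intermediate
27 | (3R,4S)-4-methylhept-5-yn-3-ol | CC[C@@H](O)[C@@H](C)C#CC | intermediate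
28 | (3R,4S,5E)-4-methyl-6-(tributylstannyl)hept-5-en-3-ol | CC[C@@H](O)[C@@H](C)/C=C(\C)[Sn](CCCC)(CCCC)CCCC | intermediate
29 | (4S)-3-[(2E,4S,5R)-5-hydroxy-4-methylhept-2-en-2-yl]-4-(6-methoxy-3,5-dimethyl-4-oxo-4H-pyran-2-yl)-2,4,6-trimethylcyclohexa-2,5-dien-1-one | CC[C@@H](O)[C@@H](C)/C=C(\C)C1=C(C)C(=O)C(C)=C[C@]1(C)c1oc(OC)c(C)c(=O)c1C | intermediate
30 | (4S)-4-(6-methoxy-3,5-dimethyl-4-oxo-4H-pyran-2-yl)-2,4,6-trimethyl-3-[(2E,4S)-4-methyl-5-oxohept-2-en-2-yl]cyclohexa-2,5-dien-1-one | CCC(=O)[C@@H](C)/C=C(\C)C1=C(C)C(=O)C(C)=C[C@]1(C)c1oc(OC)c(C)c(=O)c1C | target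

**Step count and risks**

Total step count: 17. Longest linear sequence: 11 (steps 1–4, 7–11, 16, 17); the enal branch is steps 5–6 and the stannane branch is steps 12–15.

The three steps most likely to fail:

- **Step 7** (asymmetric vinylic substitution: ee and Z retention are unproven for this nucleophile). The fallback sets out from 8 and comes back at 20. Compound 8 is added to methacrolein by a catalytic asymmetric Michael addition (same ammonium salt with Cs2CO3, or a bifunctional cinchona base) to give keto aldehyde F1. Catalytic KOt-Bu in THF at −20 °C closes the ring by intramolecular aldol addition to saturated ketol F2. TESOTf/2,6-lutidine gives silyl ether F3, and KN(SiMe3)2 with Comins' reagent gives enol triflate F4. HF·pyridine frees hydroxy enol triflate F5. IBX in DMSO oxidises it at 25 °C to enone triflate F6 and, on warming to 75 °C, dehydrogenates its C4–C5 bond to give 20.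

- **Step 9** (enol triflation: the β-silyloxy enolate may eliminate silyloxide). The fallback sets out from 16 and comes back at 20. HF·pyridine gives free ketol F7, and DMP oxidises it to vinylogous acid F8, which should prefer the cross-conjugated 3-hydroxy-dienone tautomer. O-sulfonylation with Tf2O/2,6-lutidine in CH2Cl2 at −78 °C then gives 20; the regioisomeric triflate, if formed, is removed by chromatography.

- **Step 16** (Stille coupling between two fully substituted sp2 carbons). The fallback sets out from 28, with 20 as partner, and comes back at 29. Iododestannylation (I2, CH2Cl2, 0 °C) gives vinyl iodide F9, and TESCl/imidazole gives silyl ether F10. t-BuLi (2 equiv, Et2O, −78 °C) gives alkenyllithium F11, and ZnCl2 gives alkenylzinc chloride F12. Negishi coupling with 20 (Pd[P(t-Bu)3]2, THF/NMP, 25–50 °C) gives silyl-protected coupling product F13, and HF·pyridine gives 29.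

**Further compounds**

F1 | step 7 | (4R)-4-(6-methoxy-3,5-dimethyl-4-oxo-4H-pyran-2-yl)-2,4-dimethyl-5-oxoheptanal (C2 epimers) | CCC(=O)[C@](C)(CC(C)C=O)c1oc(OC)c(C)c(=O)c1C
F2 | step 7 | (2R)-5-hydroxy-2-(6-methoxy-3,5-dimethyl-4-oxo-4H-pyran-2-yl)-2,4,6-trimethylcyclohexan-1-one (epimer mixture) | O=C1C(C)C(O)C(C)C[C@]1(C)c1oc(OC)c(C)c(=O)c1C
F3 | step 7 | (2R)-2-(6-methoxy-3,5-dimethyl-4-oxo-4H-pyran-2-yl)-2,4,6-trimethyl-5-[(triethylsilyl)oxy]cyclohexan-1-one (epimer mixture) | O=C1C(C)C(O[Si](CC)(CC)CC)C(C)C[C@]1(C)c1oc(OC)c(C)c(=O)c1C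
F4 | step 7 | (6R)-6-(6-methoxy-3,5-dimethyl-4-oxo-4H-pyran-2-yl)-2,4,6-trimethyl-3-[(triethylsilyl)oxy]cyclohex-1-en-1-yl trifluoromethanesulfonate (epimer mixture) | FC(F)(F)S(=O)(=O)OC1=C(C)C(O[Si](CC)(CC)CC)C(C)C[C@]1(C)c1oc(OC)c(C)c(=O)c1C
F5 | step 7 | (6R)-3-hydroxy-6-(6-methoxy-3,5-dimethyl-4-oxo-4H-pyran-2-yl)-2,4,6-trimethylcyclohex-1-en-1-yl trifluoromethanesulfonate (epimer mixture) | FC(F)(F)S(=O)(=O)OC1=C(C)C(O)C(C)C[C@]1(C)c1oc(OC)c(C)c(=O)c1C
F6 | step 7 | (6R)-6-(6-methoxy-3,5-dimethyl-4-oxo-4H-pyran-2-yl)-2,4,6-trimethyl-3-oxocyclohex-1-en-1-yl trifluoromethanesulfonate (C4 epimers) | FC(F)(F)S(=O)(=O)OC1=C(C)C(=O)C(C)C[C@]1(C)c1oc(OC)c(C)c(=O)c1C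
F7 | step 9 | (2R)-5-hydroxy-2-(6-methoxy-3,5-dimethyl-4-oxo-4H-pyran-2-yl)-2,4,6-trimethylcyclohex-3-en-1-one (C5/C6 epimers) | O=C1C(C)C(O)C(C)=C[C@]1(C)c1oc(OC)c(C)c(=O)c1C
F8 | step 9 | (4S)-3-hydroxy-4-(6-methoxy-3,5-dimethyl-4-oxo-4H-pyran-2-yl)-2,4,6-trimethylcyclohexa-2,5-dien-1-one | OC1=C(C)C(=O)C(C)=C[C@]1(C)c1oc(OC)c(C)c(=O)c1C
F9 | step 16 | (3R,4S,5E)-6-iodo-4-methylhept-5-en-3-ol | CC[C@@H](O)[C@@H](C)/C=C(\C)I
F10 | step 16 | triethyl{[(3R,4S,5E)-6-iodo-4-methylhept-5-en-3-yl]oxy}silane | CC[C@@H](O[Si](CC)(CC)CC)[C@@H](C)/C=C(\C)I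
F11 | step 16 | [(4S,5R)-4-methyl-5-[(triethylsilyl)oxy]hept-2-en-2-yl]lithium, alkene geometry as in F10 | CC[C@@H](O[Si](CC)(CC)CC)[C@@H](C)/C=C(\C)[Li]
F12 | step 16 | chloro[(2E,4S,5R)-4-methyl-5-[(triethylsilyl)oxy]hept-2-en-2-yl]zinc | CC[C@@H](O[Si](CC)(CC)CC)[C@@H](C)/C=C(\C)[Zn]Cl
F13 | step 16 | (4S)-4-(6-methoxy-3,5-dimethyl-4-oxo-4H-pyran-2-yl)-2,4,6-trimethyl-3-[(2E,4S,5R)-4-methyl-5-[(triethylsilyl)oxy]hept-2-en-2-yl]cyclohexa-2,5-dien-1-one | CC[C@@H](O[Si](CC)(CC)CC)[C@@H](C)/C=C(\C)C1=C(C)C(=O)C(C)=C[C@]1(C)c1oc(OC)c(C)c(=O)c1C
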